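**Retrosynthetic overview**

- Numbering: decalin C1–C10 (C3 carbinol, C4 gem-dimethyl, C5 ring-fusion CH, C8 CHMe, C9 quaternary, C10 alkene carbon), C11 = benzylic CH2; ring A = C1–C5/C10, ring B = C5–C10.
- Enabling feature: in ring B the alkene carbon C10 is at the ketone oxidation level and lies between C9 and C5, and the methyl-bearing C8 is β to C6. C9–C10–C5 is therefore the α/C=O/α′ triad of 2-methylacetoacetate and C8–C7–C6 is crotonaldehyde.
- Ring B first: an amine-catalysed domino Michael/aldol condensation/decarboxylation forms C8–C9 and C5–C6 and sets C8. C9 is then made quaternary by enolate benzylation anti to the 8-methyl (C9–C11).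
- Ring A second: C10–C1 by enol triflate/alkyl Grignard coupling; C4–C5 by epoxide-initiated radical cyclisation, which also places the C1=C10 alkene. The C3 epoxide controls C5.
- End game: C3 inverted by oxidation/reduction, CHO by ortho-lithiation, MOM removal.

Key step: step 1

Remark: the target is drawn as the open hydroxy aldehyde; its ring-closed lactol is the same compound in equilibrium and is not treated separately. Ar = 2,6-bis(methoxymethoxy)-4-[(methoxymethoxy)methyl]phenyl. Descriptors such as (3S,5R,8R,9S) use the numbering above.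

**Step 1**
Reactants: 1 tert-butyl 2-methyl-3-oxobutanoate; 2 (E)-but-2-enal
Product: 5 (5R,6S)-5,6-dimethylcyclohex-2-en-1-one, via Michael adduct 3 (not isolated), via cyclised keto ester 4 (not isolated)
Conditions: (S)-α,α-diphenylprolinol trimethylsilyl ether (10 mol%), PhCO2H (10 mol%), toluene, 0 °C → rt; then p-TsOH·H2O (20 mol%), toluene, 80 °C
Reagents that add atoms: none
Why: The secondary amine converts 2 into an E-iminium ion, to whose β-carbon the enol of keto ester 1 adds in a Michael reaction (C8–C9); acid then drives an intramolecular aldol condensation of the methyl ketone onto the liberated aldehyde (C5–C6), followed by loss of isobutene and CO2. The closest known reaction type is the amine-catalysed domino Michael/aldol condensation of β-keto esters with enals to give cyclohexenones. Ring B closes in a 6-(enolendo)-exo-trig aldol addition. C8 is set by the catalyst, whose diphenyl(silyloxy)methyl group shields one face of the iminium ion; the S catalyst is chosen because the shielding model predicts 8R. C9 is formed without control but is stereoconvergent: decarboxylation here and enolisation in step 6 make it planar, so racemic 1 and both epimers of 3, 4 and 5 funnel into one series. The step needs 1,4- rather than 1,2-addition (secured by the iminium ion) and a defined donor pattern (secured by 1, whose doubly activated carbon is the only Michael donor and whose methyl group is the only aldol donor).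

**Step 2**
Reactants: 6 5-(hydroxymethyl)benzene-1,3-diol
Product: 7 1,3-bis(methoxymethoxy)-5-[(methoxymethoxy)methyl]benzene
Conditions: NaH, MOMCl, THF/DMF, 0 °C → rt
Reagents that add atoms: chloromethyl methyl ether, COCCl
Why: Williamson-type O-alkylation of the two phenoxides and the benzylic alkoxide by chloromethyl methyl ether (MOM protection); no stereocentre is involved.

**Step 3**
Reactants: 7 1,3-bis(methoxymethoxy)-5-[(methoxymethoxy)methyl]benzene
Product: 9 2,6-bis(methoxymethoxy)-4-[(methoxymethoxy)methyl]benzaldehyde, via aryllithium 8 (not isolated)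
Conditions: n-BuLi, THF, 0 °C; DMF, 0 °C → rt; H2O
Reagents that add atoms: N,N-dimethylformamide, CN(C)C=O
Why: Directed ortho-metalation takes place at the hydrogen flanked by the two OMOM groups, which is the most acidic and doubly coordinated, and DMF formylates the aryllithium; no stereocentre is involved.

**Step 4**
Reactants: 9 2,6-bis(methoxymethoxy)-4-[(methoxymethoxy)methyl]benzaldehyde
Product: 10 {2,6-bis(methoxymethoxy)-4-[(methoxymethoxy)methyl]phenyl}methanol
Conditions: NaBH4, MeOH, 0 °C
Reagents that add atoms: none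
Why: Borohydride reduction of an aromatic aldehyde to the benzylic alcohol; no stereocentre is involved.

**Step 5**
Reactants: 10 {2,6-bis(methoxymethoxy)-4-[(methoxymethoxy)methyl]phenyl}methanol
Product: 11 2-(bromomethyl)-1,3-bis(methoxymethoxy)-5-[(methoxymethoxy)methyl]benzene
Conditions: CBr4, PPh3, CH2Cl2, 0 °C; used at once
Reagents that add atoms: tetrabromomethane, BrC(Br)(Br)Br
Why: The Appel reaction converts the primary benzylic alcohol into the bromide under neutral conditions that leave the MOM acetals intact; no stereocentre is involved.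

**Step 6**
Reactants: 5 (5R,6S)-5,6-dimethylcyclohex-2-en-1-one; 11 2-(bromomethyl)-1,3-bis(methoxymethoxy)-5-[(methoxymethoxy)methyl]benzene
Product: 13 (5R,6S)-6-(ArCH2)-5,6-dimethylcyclohex-2-en-1-one, via lithium dienolate 12 (not isolated)
Conditions: LiN(i-Pr)2, THF, −78 °C; then 11, DMPU, −78 → −20 °C
Reagents that add atoms: none
Why: Kinetic α′-deprotonation at C9 gives the cross-conjugated dienolate, and its SN2 alkylation by the benzylic bromide should occur on the face opposite the pseudo-axial 8-methyl, so that the arylmethyl group ends trans and the 9-methyl cis to the 8-methyl (9S) (enolate alkylation).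

**Step 7**
Reactants: 13 (5R,6S)-6-(ArCH2)-5,6-dimethylcyclohex-2-en-1-one
Product: 15 (5R,6S)-6-(ArCH2)-5,6-dimethylcyclohex-1-en-1-yl trifluoromethanesulfonate, via lithium enolate 14 (not isolated)
Conditions: LiBH(s-Bu)3 (L-Selectride), THF, −78 °C; then PhNTf2, −78 °C → rt
Reagents that add atoms: N-phenylbis(trifluoromethanesulfonimide), O=S(=O)(N(c1ccccc1)S(=O)(=O)C(F)(F)F)C(F)(F)F
Why: The bulky hydride adds 1,4 to the β-unsubstituted enone (conjugate reduction, 1,2-attack being blocked by the quaternary C9), and the regiodefined C10=C5 enolate is O-sulfonylated by PhNTf2; no stereocentre is touched.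

**Step 8**
Reactants: 15 (5R,6S)-6-(ArCH2)-5,6-dimethylcyclohex-1-en-1-yl trifluoromethanesulfonate; 16 5-bromo-2-methylpent-2-ene
Product: 18 2-{[(1S,6R)-1,6-dimethyl-2-(4-methylpent-3-en-1-yl)cyclohex-2-en-1-yl]methyl}-1,3-bis(methoxymethoxy)-5-[(methoxymethoxy)methyl]benzene, via Grignard reagent 17 (not isolated)
Conditions: Mg, THF, rt; then 15, Fe(acac)3 (5 mol%), THF/NMP, −30 → 0 °C
Reagents that add atoms: none
Why: Iron-catalysed Kumada-type cross-coupling of an alkenyl triflate with a primary alkyl Grignard reagent forms C10–C1 at low temperature and tolerates acetals; alkene position and stereocentres are retained.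

**Step 9**
Reactants: 18 the diene of step 8
Product: 19 (3S)-3-{2-[(5R,6S)-6-(ArCH2)-5,6-dimethylcyclohex-1-en-1-yl]ethyl}-2,2-dimethyloxirane
Conditions: L-fructose-derived Shi ketone (30 mol%), KHSO5 (as 2KHSO5·KHSO4·K2SO4), K2CO3, Bu4NHSO4, MeCN/CH2(OMe)2/aq. Na2B4O7, 0 °C
Reagents that add atoms: potassium peroxymonosulfate, [K+].[O-]S(=O)(=O)OO
Why: In the Shi epoxidation the chiral dioxirane should attack the unhindered side-chain alkene rather than the ring alkene shielded by the quaternary C9, and the spiro transition-state model predicts the 3S epoxide from the L-fructose-derived ketone.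

**Step 10**
Reactants: 19 the (3S)-epoxide of step 9
Product: 20 (3S,5R,8R,9S)-9-(ArCH2)-4,4,8,9-tetramethyl-Δ1(10)-octalin-3-ol (3β-alcohol)
Conditions: Cp2TiCl2, Mn dust, THF, rt (gives Cp2TiCl); then 19, THF, rt; aq. NaH2PO4
Reagents that add atoms: none
Why: Trivalent titanium (Cp2TiCl) opens the epoxide homolytically to the tertiary C4 radical, which cyclises 6-endo onto C5 of the ring B alkene through a chair with the titanium alkoxide equatorial, so that the 3S centre places H5 trans to the oxygen (5R); the tertiary C10 radical is trapped by a second Cp2TiCl and loses the less hindered C1 hydrogen to give the C1=C10 alkene (titanocene-mediated reductive epoxide opening/radical cyclisation of epoxy-olefins).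

**Step 11**
Reactants: 20 the 3β-alcohol of step 10
Product: 21 (5R,8R,9S)-9-(ArCH2)-4,4,8,9-tetramethyl-Δ1(10)-octalin-3-one
Conditions: Dess–Martin periodinane, NaHCO3, CH2Cl2, 0 °C → rt
Reagents that add atoms: none
Why: Dess–Martin oxidation of the secondary alcohol under buffered conditions avoids conjugation of the β,γ-unsaturated ketone; C3 becomes trigonal and the other centres are untouched.

**Step 12**
Reactants: 21 the 3-ketone of step 11
Product: 22 (3R,5R,8R,9S)-9-(ArCH2)-4,4,8,9-tetramethyl-Δ1(10)-octalin-3-ol (3α-alcohol)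
Conditions: LiBH(s-Bu)3 (L-Selectride), THF, −78 °C; H2O
Reagents that add atoms: none
Why: Equatorial delivery of the bulky hydride, as is usual for hindered 4,4-dimethyl-3-ketones, should give the axial 3α (3R) alcohol cis to H5 (ketone reduction).

**Step 13**
Reactants: 22 the 3α-alcohol of step 12
Product: 24 2,4-bis(methoxymethoxy)-6-[(methoxymethoxy)methyl]-3-{[(1S,2R,4aR,6R)-6-hydroxy-1,2,5,5-tetramethyl-1,2,3,4,4a,5,6,7-octahydronaphthalen-1-yl]methyl}benzaldehyde, via dilithio species 23 (not isolated)
Conditions: n-BuLi (3 equiv), TMEDA, THF, −20 → 0 °C; DMF, −78 °C → rt; H2O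
Reagents that add atoms: N,N-dimethylformamide, CN(C)C=O
Why: After deprotonation of the C3 hydroxyl, directed ortho-metalation occurs at one of the two equivalent ring positions flanked by OMOM and CH2OMOM (the position between the two OMOM groups is blocked by C11), and DMF formylates the aryllithium; no stereocentre is affected.

**Step 14**
Reactants: 24 the protected aldehyde of step 13
Product: 25 2,4-dihydroxy-6-(hydroxymethyl)-3-{[(1S,2R,4aR,6R)-6-hydroxy-1,2,5,5-tetramethyl-1,2,3,4,4a,5,6,7-octahydronaphthalen-1-yl]methyl}benzaldehyde (target)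
Conditions: 3 M aq. HCl/THF, rt → 40 °C
Reagents that add atoms: none
Why: Acid-catalysed hydrolysis of the three methoxymethyl acetals under conditions chosen to leave the hindered trisubstituted alkene unprotonated; no stereocentre is affected.

**Compound list**

1 | tert-butyl 2-methyl-3-oxobutanoate (racemic) | CC(=O)C(C)C(=O)OC(C)(C)C | starting material
2 | (E)-but-2-enal | C/C=C/C=O | starting material
3 | tert-butyl (3R)-2-acetyl-2,3-dimethyl-5-oxopentanoate (both C2 epimers) | C[C@@H](C(C)(C(C)=O)C(=O)OC(C)(C)C)CC=O | intermediate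
4 | tert-butyl (6R)-1,6-dimethyl-2-oxocyclohex-3-ene-1-carboxylate (both C1 epimers) | C[C@@H]1CC=CC(=O)C1(C)C(=O)OC(C)(C)C | intermediate
5 | (5R,6S)-5,6-dimethylcyclohex-2-en-1-one (trans; carried on together with its 6-epimer) | C[C@@H]1CC=CC(=O)[C@H]1C | intermediate
6 | 5-(hydroxymethyl)benzene-1,3-diol | OCc1cc(O)cc(O)c1 | starting material
7 | 1,3-bis(methoxymethoxy)-5-[(methoxymethoxy)methyl]benzene | COCOCc1cc(OCOC)cc(OCOC)c1 | intermediate
8 | {2,6-bis(methoxymethoxy)-4-[(methoxymethoxy)methyl]phenyl}lithium | [Li]c1c(OCOC)cc(COCOC)cc1OCOC | intermediate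
9 | 2,6-bis(methoxymethoxy)-4-[(methoxymethoxy)methyl]benzaldehyde | O=Cc1c(OCOC)cc(COCOC)cc1OCOC | intermediate
10 | {2,6-bis(methoxymethoxy)-4-[(methoxymethoxy)methyl]phenyl}methanol | OCc1c(OCOC)cc(COCOC)cc1OCOC | intermediate
11 | 2-(bromomethyl)-1,3-bis(methoxymethoxy)-5-[(methoxymethoxy)methyl]benzene | BrCc1c(OCOC)cc(COCOC)cc1OCOC | intermediate
12 | lithium (3R)-2,3-dimethylcyclohexa-1,5-dien-1-olate | C[C@@H]1CC=CC(O[Li])=C1C | intermediate
13 | (5R,6S)-6-{[2,6-bis(methoxymethoxy)-4-[(methoxymethoxy)methyl]phenyl]methyl}-5,6-dimethylcyclohex-2-en-1-one | C[C@@H]1CC=CC(=O)[C@@]1(C)Cc1c(OCOC)cc(COCOC)cc1OCOC | intermediate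
14 | lithium (5R,6S)-6-(ArCH2)-5,6-dimethylcyclohex-1-en-1-olate | C[C@@H]1CCC=C(O[Li])[C@@]1(C)Cc1c(OCOC)cc(COCOC)cc1OCOC | intermediate
15 | (5R,6S)-6-(ArCH2)-5,6-dimethylcyclohex-1-en-1-yl trifluoromethanesulfonate | C[C@@H]1CCC=C(OS(=O)(=O)C(F)(F)F)[C@@]1(C)Cc1c(OCOC)cc(COCOC)cc1OCOC | intermediate
16 | 5-bromo-2-methylpent-2-ene | CC(C)=CCCBr | starting material
17 | (4-methylpent-3-en-1-yl)magnesium bromide | CC(C)=CCC[Mg]Br | intermediate
18 | 2-{[(1S,6R)-1,6-dimethyl-2-(4-methylpent-3-en-1-yl)cyclohex-2-en-1-yl]methyl}-1,3-bis(methoxymethoxy)-5-[(methoxymethoxy)methyl]benzene | C[C@@H]1CCC=C(CCC=C(C)C)[C@@]1(C)Cc1c(OCOC)cc(COCOC)cc1OCOC | intermediate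
19 | (3S)-3-{2-[(5R,6S)-6-(ArCH2)-5,6-dimethylcyclohex-1-en-1-yl]ethyl}-2,2-dimethyloxirane | C[C@@H]1CCC=C(CC[C@@H]2OC2(C)C)[C@@]1(C)Cc1c(OCOC)cc(COCOC)cc1OCOC | intermediate
20 | (3S,5R,8R,9S)-9-(ArCH2)-4,4,8,9-tetramethyl-Δ1(10)-octalin-3-ol (3β-OH, trans to H5) | C[C@@H]1CC[C@@H]2C(=CC[C@H](O)C2(C)C)[C@@]1(C)Cc1c(OCOC)cc(COCOC)cc1OCOC | intermediate
21 | (5R,8R,9S)-9-(ArCH2)-4,4,8,9-tetramethyl-Δ1(10)-octalin-3-one | C[C@@H]1CC[C@@H]2C(=CCC(=O)C2(C)C)[C@@]1(C)Cc1c(OCOC)cc(COCOC)cc1OCOC | intermediate
22 | (3R,5R,8R,9S)-9-(ArCH2)-4,4,8,9-tetramethyl-Δ1(10)-octalin-3-ol (3α-OH, cis to H5) | C[C@@H]1CC[C@@H]2C(=CC[C@@H](O)C2(C)C)[C@@]1(C)Cc1c(OCOC)cc(COCOC)cc1OCOC | intermediate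
23 | lithium alkoxide/aryllithium derived from 22 (Li on O3 and on the ring carbon between OMOM and CH2OMOM) | C[C@@H]1CC[C@@H]2C(=CC[C@@H](O[Li])C2(C)C)[C@@]1(C)Cc1c(OCOC)c([Li])c(COCOC)cc1OCOC | intermediate
24 | 2,4-bis(methoxymethoxy)-6-[(methoxymethoxy)methyl]-3-{[(1S,2R,4aR,6R)-6-hydroxy-1,2,5,5-tetramethyl-1,2,3,4,4a,5,6,7-octahydronaphthalen-1-yl]methyl}benzaldehyde | C[C@@H]1CC[C@@H]2C(=CC[C@@H](O)C2(C)C)[C@@]1(C)Cc1c(OCOC)c(C=O)c(COCOC)cc1OCOC | intermediate
25 | 2,4-dihydroxy-6-(hydroxymethyl)-3-{[(1S,2R,4aR,6R)-6-hydroxy-1,2,5,5-tetramethyl-1,2,3,4,4a,5,6,7-octahydronaphthalen-1-yl]methyl}benzaldehyde | C[C@@H]1CC[C@@H]2C(=CC[C@@H](O)C2(C)C)[C@@]1(C)Cc1c(O)cc(CO)c(C=O)c1O | target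

**Step count and risks**

Total step count: 14. Longest linear sequence: 13 steps (from 6: steps 2–5, then 6–14); from 1 and 2 the sequence is 10 steps (steps 1, 6–14).

The three steps most likely to fail:

Step 10 (ring A closure). The tertiary radical may be reduced or eliminated before it cyclises, the C10 radical may lose hydrogen toward C5 instead of C1, or the chair dictated by the epoxide may be overridden by ring B so that facial selectivity at C5 is poor. The fallback closes ring A by a cationic route without the epoxide and sets out from diene 18. Hg(OTf)2·PhNMe2 in MeNO2 at −20 °C adds divalent mercury to the side-chain alkene, C5 of the ring B alkene opens the mercurinium ion, C1 loses a proton, and aqueous NaCl gives the 3β-chloromercurio bicycle F1. Oxidative demercuration (NaBH4, O2, DMF) gives the C3 alcohols as the epimer pair 20 and 22, and Dess–Martin oxidation of this pair rejoins the route at ketone 21.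

Step 6 (quaternary centre at C9). SN2 displacement at the doubly ortho-substituted benzylic bromide may be too slow against the tetrasubstituted enolate carbon, so that proton transfer, O-alkylation or decomposition of the labile bromide take over. The fallback delivers the benzyl group from an ester oxygen by palladium and sets out from alcohol 10. DMAP-catalysed transesterification with methyl 2-methyl-3-oxobutanoate (toluene, reflux) gives the arylmethyl 2-methyl-3-oxobutanoate F2. The amine-catalysed Michael addition of step 1 to 2, followed by piperidinium acetate for the aldol condensation, gives the arylmethyl (6R)-1,6-dimethyl-2-oxocyclohex-3-ene-1-carboxylate F3. Pd(PPh3)4 in toluene at 80 °C then effects decarboxylative benzylation: zerovalent palladium ionises the electron-rich benzylic ester, CO2 is lost, and the dienolate attacks the η3-benzyl complex anti to the 8-methyl. This rejoins the route at 13.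

Step 1 (key step). The α-branched keto ester may add too slowly to the iminium ion, so that self-condensation of 2 or a poorly face-selective background addition competes. The fallback introduces the 9-methyl by enolate alkylation and sets out from 2. The same amine/acid sequence with the unbranched tert-butyl 3-oxobutanoate gives (5R)-5-methylcyclohex-2-en-1-one F4, and LiN(i-Pr)2 followed by MeI in THF at −78 °C methylates C9 and rejoins the route at 5.

**Further compounds**

F1 | step 10 | (3S,5R,8R,9S)-9-(ArCH2)-3-(chloromercurio)-4,4,8,9-tetramethyl-Δ1(10)-octalin | C[C@@H]1CC[C@@H]2C(=CC[C@H]([Hg]Cl)C2(C)C)[C@@]1(C)Cc1c(OCOC)cc(COCOC)cc1OCOC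
F2 | step 6 | {2,6-bis(methoxymethoxy)-4-[(methoxymethoxy)methyl]phenyl}methyl 2-methyl-3-oxobutanoate | CC(=O)C(C)C(=O)OCc1c(OCOC)cc(COCOC)cc1OCOC
F3 | step 6 | {2,6-bis(methoxymethoxy)-4-[(methoxymethoxy)methyl]phenyl}methyl (6R)-1,6-dimethyl-2-oxocyclohex-3-ene-1-carboxylate (both C1 epimers) | C[C@@H]1CC=CC(=O)C1(C)C(=O)OCc1c(OCOC)cc(COCOC)cc1OCOC
F4 | step 1 | (5R)-5-methylcyclohex-2-en-1-one | C[C@@H]1CC=CC(=O)C1
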